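## Retrosynthetic overview

1. Feature: the 12-membered ring contains a diaryl ether oxygen. It links the ring A carbon para to CH3 (meta to the lactone carbonyl) to the ring B carbon para to the phenol OH (ortho to the Z-alkenyl carbon). Neither carbon is activated for substitution, but the same two atoms are easily bridged as O–C(=O).
2. Key disconnection: CO is put back between that ring A carbon and the oxygen. This gives 13-membered dilactone 24, a mixed aryl/alkyl diester of 4-methylisophthalic acid. In the forward direction, nickel-mediated loss of CO contracts 24 to diaryl ether lactone 25.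
3. Dilactone 24 comes from seco acid 22 by phenol macrolactonization at the unhindered ring A acid. Seco acid 22 comes from ring B bromide 19 and alkyne ester 14 by Sonogashira coupling, then Lindlar semihydrogenation to set the Z-alkene.
4. Ester 14 comes from half ester 13 (hindered acid free) and alkynol 10. The syn C1/C2 diol comes from hexanal by asymmetric (Z)-alkoxyallylboration, which leaves C1–OH free and C2–O already protected as a MOM ether.
5. Ring order: rings A and B are bought. The 13-membered ring forms in step 16 and the 12-membered ring in step 17. One acid step then frees C2–OH, the phenol and the aldehyde.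

Key step: step 17

Locants: C1 is the pentyl-bearing carbinol carbon and C2 is the allylic carbinol carbon. Ring A is the methylbenzoate ring and ring B is the formylphenol ring.

Remark on ring A: partial saponification of dimethyl 4-methylisophthalate would free the unhindered acid, which is the wrong one for the first esterification. Half ester 13 is therefore made by carboxylation of methyl 3-iodo-4-methylbenzoate.

Remark on protecting groups: C2–O carries a MOM ether because the allylboration delivers the diol already differentiated in that form. A single acid step clears all three acetals at the end.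

## Route

Step 1
Reactants: 1 allyl alcohol
Product: 2 allyl methoxymethyl ether (3-(methoxymethoxy)prop-1-ene)
Conditions: MOMCl, i-Pr2NEt, CH2Cl2, 0 °C to rt; distillation
Reagents that add atoms: chloromethyl methyl ether (MOMCl), COCCl
Why: O-alkylation of a primary alcohol with an α-chloro ether (MOM protection) is routine and supplies the unit that becomes C2 and the adjoining alkene carbon.

Step 2
Reactants: 2 allyl methoxymethyl ether; 3 hexanal
Product: 5 (3S,4S)-3-(methoxymethoxy)non-1-en-4-ol, via (Z)-alkoxyallylborane 4 (not isolated)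
Conditions: 2, s-BuLi, THF, −78 °C; (+)-B-methoxydiisopinocampheylborane [from (−)-α-pinene], −78 °C; BF3·OEt2, then 3, −78 °C; NaOH, H2O2, 0 °C to rt
Reagents that add atoms: none
Why: In the Brown asymmetric alkoxyallylboration the chelated Z-allyllithium gives Z-borane 4, which adds to hexanal through a closed chair transition state, so the Z geometry sets the syn C1/C2 relation and the isopinocampheyl groups from (−)-α-pinene select the aldehyde face that gives (S) at both centres, with C1–OH free and C2–O protected.

Step 3
Reactants: 5 (3S,4S)-3-(methoxymethoxy)non-1-en-4-ol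
Product: 6 tert-butyl{[(3S,4S)-3-(methoxymethoxy)non-1-en-4-yl]oxy}dimethylsilane
Conditions: TBSCl, imidazole, DMF, rt
Reagents that add atoms: tert-butyldimethylsilyl chloride (TBSCl), CC(C)(C)[Si](C)(C)Cl
Why: Standard silyl ether formation masks C1–OH, so steps 4 and 5 never expose a β-hydroxy aldehyde prone to retro-aldol cleavage.

Step 4
Reactants: 6 TBS ether of 5
Product: 8 (2R,3S)-3-(tert-butyldimethylsilyloxy)-2-(methoxymethoxy)octanal, via secondary ozonide 7 (not isolated)
Conditions: O3, CH2Cl2, −78 °C; PPh3, −78 °C to rt
Reagents that add atoms: ozone, [O-][O+]=O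
Why: Ozonolysis with reductive work-up cleaves the only C=C bond and leaves the silyl ether, the acetal and both stereocentres untouched at −78 °C (the descriptor at C2 changes only because CHO outranks C1).

Step 5
Reactants: 8 (2R,3S)-3-(tert-butyldimethylsilyloxy)-2-(methoxymethoxy)octanal
Product: 9 tert-butyl{[(3S,4S)-3-(methoxymethoxy)non-1-yn-4-yl]oxy}dimethylsilane
Conditions: dimethyl (1-diazo-2-oxopropyl)phosphonate, K2CO3, MeOH, 0 °C to rt
Reagents that add atoms: dimethyl (1-diazo-2-oxopropyl)phosphonate, COP(=O)(OC)C(=[N+]=[N-])C(C)=O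
Why: The Ohira–Bestmann homologation (Seyferth–Gilbert type) converts the aldehyde into the terminal alkyne under carbonate base, which is mild enough that α-alkoxy aldehydes normally keep their configuration.

Step 6
Reactants: 9 silyl-protected alkyne
Product: 10 (3S,4S)-3-(methoxymethoxy)non-1-yn-4-ol
Conditions: TBAF, THF, 0 °C to rt
Reagents that add atoms: none
Why: Fluoride-induced desilylation frees C1–OH, and the MOM ether and the terminal alkyne are inert to TBAF.

Step 7
Reactants: 11 methyl 3-iodo-4-methylbenzoate
Product: 13 5-(methoxycarbonyl)-2-methylbenzoic acid, via arylmagnesium chloride 12 (not isolated)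
Conditions: i-PrMgCl·LiCl, THF, −40 °C; CO2 (gas), −40 to 0 °C; 1 M HCl
Reagents that add atoms: carbon dioxide, O=C=O
Why: Iodine–magnesium exchange with the turbo-Grignard reagent outruns attack on the ester at −40 °C, and carboxylation of 12 places the free acid unambiguously ortho to the methyl group.

Step 8
Reactants: 10 (3S,4S)-3-(methoxymethoxy)non-1-yn-4-ol; 13 5-(methoxycarbonyl)-2-methylbenzoic acid
Product: 14 1-methyl 3-[(3S,4S)-3-(methoxymethoxy)non-1-yn-4-yl] 4-methylisophthalate
Conditions: DIC, DMAP, CH2Cl2, 0 °C to rt
Reagents that add atoms: none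
Why: Steglich esterification with DMAP as acyl-transfer catalyst joins the mono-ortho-substituted acid to the only free hydroxyl, with retention at C1 because the C1–O bond is not broken.

Step 9
Reactants: 15 2,5-dihydroxybenzaldehyde
Product: 16 2-bromo-3,6-dihydroxybenzaldehyde
Conditions: Br2, CHCl3, 0 °C to rt
Reagents that add atoms: bromine, BrBr
Why: In this electrophilic aromatic bromination the 5-OH is the stronger donor because the 2-OH is tied up in a hydrogen bond to the formyl group, its para position is blocked, and bond fixation in the chelated salicylaldehyde directs attack to C6 next to the formyl group, which is the known outcome for this substrate.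

Step 10
Reactants: 16 2-bromo-3,6-dihydroxybenzaldehyde
Product: 17 2-bromo-3-(tert-butyldimethylsilyloxy)-6-hydroxybenzaldehyde
Conditions: TBSCl (1.05 equiv), imidazole, CH2Cl2, 0 °C
Reagents that add atoms: tert-butyldimethylsilyl chloride (TBSCl), CC(C)(C)[Si](C)(C)Cl
Why: The silylation is chemoselective because the 6-OH is locked in a hydrogen bond to the formyl oxygen and is much less nucleophilic, so one equivalent of TBSCl should take the 3-OH next to bromine, which is the future ester and ether oxygen.

Step 11
Reactants: 17 2-bromo-3-(tert-butyldimethylsilyloxy)-6-hydroxybenzaldehyde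
Product: 18 2-bromo-3-(tert-butyldimethylsilyloxy)-6-(methoxymethoxy)benzaldehyde
Conditions: MOMCl (excess), i-Pr2NEt, CH2Cl2, 0 to 40 °C
Reagents that add atoms: chloromethyl methyl ether (MOMCl), COCCl
Why: MOM protection by O-alkylation of the remaining chelated phenol proceeds with excess reagent, and the aryl silyl ether and the aldehyde are inert to it.

Step 12
Reactants: 18 2-bromo-3-(tert-butyldimethylsilyloxy)-6-(methoxymethoxy)benzaldehyde
Product: 19 [2-bromo-3-(1,3-dioxolan-2-yl)-4-(methoxymethoxy)phenoxy](tert-butyl)dimethylsilane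
Conditions: TMSOCH2CH2OTMS, TMSOTf (5 mol %), CH2Cl2, −78 to −20 °C; pyridine quench
Reagents that add atoms: 1,2-bis(trimethylsilyloxy)ethane, C[Si](C)(C)OCCO[Si](C)(C)C
Why: Noyori acetalization under aprotic conditions converts even hindered aryl aldehydes at low temperature, where the aryl MOM and aryl silyl ethers should survive the catalytic silyl triflate.

Step 13
Reactants: 14 alkyne ester; 19 ring B bromide
Product: 20 1-methyl 3-{(3S,4S)-1-[2-(tert-butyldimethylsilyloxy)-6-(1,3-dioxolan-2-yl)-5-(methoxymethoxy)phenyl]-3-(methoxymethoxy)non-1-yn-4-yl} 4-methylisophthalate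
Conditions: PdCl2(PhCN)2 (5 mol %), [HP(t-Bu)3]BF4 (10 mol %), CuI (5 mol %), i-Pr2NH, 1,4-dioxane, rt to 45 °C, argon
Reagents that add atoms: none
Why: This is a Sonogashira coupling in which the bulky electron-rich P(t-Bu)3 lets zerovalent palladium insert into hindered electron-rich aryl bromides near room temperature, and the hindered amine spares both esters and the aryl silyl ether.

Step 14
Reactants: 20 aryl alkyne
Product: 21 1-methyl 3-{(1Z,3S,4S)-1-[2-(tert-butyldimethylsilyloxy)-6-(1,3-dioxolan-2-yl)-5-(methoxymethoxy)phenyl]-3-(methoxymethoxy)non-1-en-4-yl} 4-methylisophthalate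
Conditions: H2 (1 atm), Pd/CaCO3 poisoned with Pb(OAc)2 (Lindlar catalyst), quinoline, EtOAc, rt
Reagents that add atoms: none
Why: Lindlar semihydrogenation delivers both hydrogens to one face of the alkyne on the poisoned palladium surface and so sets the Z-alkene, with no other reducible group present.

Step 15
Reactants: 21 Z-alkene diester
Product: 22 3-({(1Z,3S,4S)-1-[6-(1,3-dioxolan-2-yl)-2-hydroxy-5-(methoxymethoxy)phenyl]-3-(methoxymethoxy)non-1-en-4-yl}oxycarbonyl)-4-methylbenzoic acid (seco acid)
Conditions: LiOH (4 equiv), THF/MeOH/H2O, rt, argon; cold 0.5 M HCl to pH 4–5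
Reagents that add atoms: lithium hydroxide, [Li+].[OH-]
Why: In this saponification hydroxide cleaves the unhindered aryl methyl ester and the aryl silyl ether in one operation, whereas the secondary alkyl ester shielded by the ortho methyl group and branched C1 reacts far more slowly and the acetals are inert to base.

Step 16
Reactants: 22 seco acid
Product: 24 protected 13-membered dilactone (C1 S, C2 S, Z-alkene; aryl ester between the ring A acid para to CH3 and the ring B oxygen; MOM ethers on C2–O and on ring B; 1,3-dioxolan-2-yl on ring B), via mixed anhydride 23 (not isolated)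
Conditions: 2-methyl-6-nitrobenzoic anhydride (MNBA), DMAP, CH2Cl2, rt, slow addition of 22 (final about 2 mM)
Reagents that add atoms: none
Why: In the Shiina macrolactonization MNBA activates the unhindered ring A acid as 23, DMAP passes this acyl group to the ring B phenol (the only free hydroxyl), and slow addition favours closure of the 13-membered ring over oligomerization.

Step 17
Reactants: 24 protected 13-membered dilactone
Product: 25 protected 12-membered diaryl ether macrolactone (C1 S, C2 S, Z-alkene; MOM ethers on C2–O and on ring B; 1,3-dioxolan-2-yl on ring B)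
Conditions: Ni(cod)2 (20 mol %), 3,4-bis(dicyclohexylphosphino)thiophene (40 mol %), K3PO4 (1.5 equiv), toluene (0.01 M), 150 °C, sealed vessel with large argon headspace
Reagents that add atoms: none
Why: Proposed new method: zerovalent nickel carrying the electron-rich chelating bisphosphine should insert into the C(acyl)–O bond of the aryl ester of 24, the acylnickel aryloxide should extrude CO at 150 °C, and C–O reductive elimination from the ring A aryl–nickel–aryloxide should join the ring A carbon para to the methyl group to the ring B oxygen. The closest known reaction type is the decarbonylative etherification of aryl esters of azine and other electron-poor aromatic acids with Ni(cod)2 or Pd(OAc)2 and this ligand, which has been shown neither on a macrolactone nor on an alkyl-substituted isophthalate. The 12-membered ring closes by contraction of the 13-membered one, because the aryl carbon and the aryloxide oxygen stay tethered on one metal in a 13-membered nickelacycle and only have to eliminate reductively; the moderate dilution serves only to suppress aryloxide exchange between nickel centres. No stereocentre is formed, and C1 and C2 keep their C–O bonds. The step must discriminate between two esters on the same arene, and the substrate secures this because only the ring B aryloxide is a good enough leaving group for oxidative addition, whereas the secondary alkyl benzoate at C1 has a much stronger C(acyl)–O bond and an ortho methyl shield. The ester meta to the nickel-bearing carbon lowers the electron density of ring A, which should help reductive elimination, and the Z-alkene is held in place by the ring.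

Step 18
Reactants: 25 protected 12-membered diaryl ether macrolactone
Product: 26 CNP0238900.1 (target)
Conditions: 3 M aq HCl, THF, 45 °C
Reagents that add atoms: water, O
Why: Acid-catalysed acetal hydrolysis removes both MOM ethers and the dioxolane by cleavage at the acetal carbons, so the C1–O and C2–O bonds keep their configuration, and leaving out an alcohol cosolvent prevents the aldehyde and C2–OH from being trapped as a mixed cyclic acetal.

## Compound list

1 | allyl alcohol | C=CCO | starting material
2 | allyl methoxymethyl ether | C=CCOCOC | intermediate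
3 | hexanal | CCCCCC=O | starting material
4 | [(Z)-3-(methoxymethoxy)allyl]diisopinocampheylborane (isopinocampheyl groups from (−)-α-pinene) | COCO/C=C\CB([C@H]1C[C@H]2C[C@@H]([C@@H]1C)C2(C)C)[C@H]1C[C@H]2C[C@@H]([C@@H]1C)C2(C)C | intermediate
5 | (3S,4S)-3-(methoxymethoxy)non-1-en-4-ol | CCCCC[C@H](O)[C@@H](OCOC)C=C | intermediate
6 | tert-butyl{[(3S,4S)-3-(methoxymethoxy)non-1-en-4-yl]oxy}dimethylsilane | CCCCC[C@H](O[Si](C)(C)C(C)(C)C)[C@@H](OCOC)C=C | intermediate
7 | secondary ozonide of 6 (3-substituted 1,2,4-trioxolane, ring carbon undefined) | CCCCC[C@H](O[Si](C)(C)C(C)(C)C)[C@@H](OCOC)C1OCOO1 | intermediate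
8 | (2R,3S)-3-(tert-butyldimethylsilyloxy)-2-(methoxymethoxy)octanal | CCCCC[C@H](O[Si](C)(C)C(C)(C)C)[C@@H](OCOC)C=O | intermediate
9 | tert-butyl{[(3S,4S)-3-(methoxymethoxy)non-1-yn-4-yl]oxy}dimethylsilane | CCCCC[C@H](O[Si](C)(C)C(C)(C)C)[C@@H](OCOC)C#C | intermediate
10 | (3S,4S)-3-(methoxymethoxy)non-1-yn-4-ol | CCCCC[C@H](O)[C@@H](OCOC)C#C | intermediate
11 | methyl 3-iodo-4-methylbenzoate | COC(=O)c1ccc(C)c(I)c1 | starting material
12 | [5-(methoxycarbonyl)-2-methylphenyl]magnesium chloride (LiCl complex) | COC(=O)c1ccc(C)c([Mg]Cl)c1 | intermediate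
13 | 5-(methoxycarbonyl)-2-methylbenzoic acid | COC(=O)c1ccc(C)c(c1)C(=O)O | intermediate
14 | 1-methyl 3-[(3S,4S)-3-(methoxymethoxy)non-1-yn-4-yl] 4-methylisophthalate | CCCCC[C@H](OC(=O)c1cc(ccc1C)C(=O)OC)[C@@H](OCOC)C#C | intermediate
15 | 2,5-dihydroxybenzaldehyde | O=Cc1cc(O)ccc1O | starting material
16 | 2-bromo-3,6-dihydroxybenzaldehyde | O=Cc1c(O)ccc(O)c1Br | intermediate
17 | 2-bromo-3-(tert-butyldimethylsilyloxy)-6-hydroxybenzaldehyde | O=Cc1c(O)ccc(O[Si](C)(C)C(C)(C)C)c1Br | intermediate
18 | 2-bromo-3-(tert-butyldimethylsilyloxy)-6-(methoxymethoxy)benzaldehyde | COCOc1ccc(O[Si](C)(C)C(C)(C)C)c(Br)c1C=O | intermediate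
19 | [2-bromo-3-(1,3-dioxolan-2-yl)-4-(methoxymethoxy)phenoxy](tert-butyl)dimethylsilane | COCOc1ccc(O[Si](C)(C)C(C)(C)C)c(Br)c1C1OCCO1 | intermediate
20 | aryl alkyne diester (Sonogashira product, 3S,4S) | CCCCC[C@H](OC(=O)c1cc(ccc1C)C(=O)OC)[C@@H](OCOC)C#Cc1c(O[Si](C)(C)C(C)(C)C)ccc(OCOC)c1C1OCCO1 | intermediate
21 | Z-alkene diester (1Z,3S,4S) | CCCCC[C@H](OC(=O)c1cc(ccc1C)C(=O)OC)[C@@H](OCOC)/C=C\c1c(O[Si](C)(C)C(C)(C)C)ccc(OCOC)c1C1OCCO1 | intermediate
22 | seco acid (free ring A acid para to CH3, free ring B phenol; 1Z,3S,4S) | CCCCC[C@H](OC(=O)c1cc(ccc1C)C(=O)O)[C@@H](OCOC)/C=C\c1c(O)ccc(OCOC)c1C1OCCO1 | intermediate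
23 | mixed 2-methyl-6-nitrobenzoic anhydride of seco acid 22 | CCCCC[C@H](OC(=O)c1cc(ccc1C)C(=O)OC(=O)c1c(C)cccc1[N+](=O)[O-])[C@@H](OCOC)/C=C\c1c(O)ccc(OCOC)c1C1OCCO1 | intermediate
24 | protected 13-membered dilactone (key-step precursor) | CCCCC[C@@H]1OC(=O)c2cc(ccc2C)C(=O)Oc2ccc(OCOC)c(C3OCCO3)c2/C=C\[C@@H]1OCOC | intermediate
25 | protected 12-membered diaryl ether macrolactone (key-step product) | CCCCC[C@@H]1OC(=O)c2cc(ccc2C)Oc2ccc(OCOC)c(C3OCCO3)c2/C=C\[C@@H]1OCOC | intermediate
26 | CNP0238900.1 | CCCCC[C@@H]1OC(=O)c2cc(ccc2C)Oc2ccc(O)c(C=O)c2/C=C\[C@@H]1O | target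

## Step count and risks

Total step count: 18.
Longest linear sequence: 13 steps (steps 1–6, 8, 13–18).

**Step 17 (ring contraction).**
- What may go wrong:
  - Oxidative addition may stall on a benzoate that lacks an azine nitrogen.
  - Released CO may tie up nickel as carbonyl complexes.
  - The organonickel species may be protonated, or may exchange aryloxides between metal centres and give oligomers.
  - Nickel may engage the allylic C2–O bond or isomerize the alkene at 150 °C.
- Fallback: known chemistry, setting out from 19 and 10 and returning at 25.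
  - The aryl silyl ether of 19 would be cleaved (TBAF, THF, 0 °C) to 2-bromo-3-(1,3-dioxolan-2-yl)-4-(methoxymethoxy)phenol F1.
  - Chan–Lam coupling of F1 with commercial [3-(methoxycarbonyl)-4-methylphenyl]boronic acid (Cu(OAc)2, pyridine, 4 Å molecular sieves, CH2Cl2, air, rt) would set the diaryl ether in open-chain form as the methyl 5-aryloxy-2-methylbenzoate F2.
  - Sonogashira coupling of F2 with alkynol 10 under the conditions of step 13 would give the aryl alkyne F3.
  - Lindlar semihydrogenation would give the Z-alkene F4, and LiOH (THF/MeOH/H2O, 50 °C) the hydroxy acid F5.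
  - Shiina macrolactonization (MNBA, DMAP, CH2Cl2, high dilution) between the ring A acid and C1–OH would close the 12-membered ring to 25.

**Step 16 (phenol macrolactonization).**
- What may go wrong: oligomerization may outrun closure of a rigid 13-membered ring, or the reagent's own acyl group may be transferred to the phenol.
- Fallback: sets out from 10 and 19 and returns at 24. The acyl carbon is brought in as CO and the ring closes on palladium instead of by acyl substitution.
  - Sonogashira coupling of 10 with 19 would give the aryl alkynol F6, and Lindlar semihydrogenation the Z-alkenol F7.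
  - Steglich esterification with commercial 5-iodo-2-methylbenzoic acid would give the iodobenzoate F8, and TBAF at 0 °C the iodo phenol F9.
  - Carbonylative macrolactonization (Pd(OAc)2, Xantphos, CO 1 atm, Et3N, toluene, 80 °C, slow addition) would trap the acylpalladium species with the tethered phenol to give 24.

**Step 13 (Sonogashira coupling).**
- What may go wrong:
  - Insertion into the doubly ortho-substituted, electron-rich C–Br bond may be slow.
  - The alkyne may homocouple.
  - The aryl silyl ether may be lost, followed by cyclization of the ortho-alkynylphenol to a benzofuran.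
- Fallback: sets out from 14 and 19 and returns at 21, bypassing steps 13 and 14.
  - Rhodium-catalysed trans-hydroboration of 14 ([Rh(cod)Cl]2, P(i-Pr)3, Et3N, pinacolborane, cyclohexane, rt) would give the Z-alkenylboronate F10.
  - Suzuki–Miyaura coupling of F10 with 19 (Pd(OAc)2, SPhos, K3PO4, THF/H2O, 40 °C) would form the ring B–alkenyl bond with retention of the Z geometry.

## Further compounds

F1 | step 17 | 2-bromo-3-(1,3-dioxolan-2-yl)-4-(methoxymethoxy)phenol | COCOc1ccc(O)c(Br)c1C1OCCO1
F2 | step 17 | methyl 5-[2-bromo-3-(1,3-dioxolan-2-yl)-4-(methoxymethoxy)phenoxy]-2-methylbenzoate | COC(=O)c1cc(ccc1C)Oc1ccc(OCOC)c(C2OCCO2)c1Br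
F3 | step 17 | methyl 5-{3-(1,3-dioxolan-2-yl)-2-[(3S,4S)-4-hydroxy-3-(methoxymethoxy)non-1-yn-1-yl]-4-(methoxymethoxy)phenoxy}-2-methylbenzoate | CCCCC[C@H](O)[C@@H](OCOC)C#Cc1c(Oc2ccc(C)c(c2)C(=O)OC)ccc(OCOC)c1C1OCCO1
F4 | step 17 | methyl 5-{3-(1,3-dioxolan-2-yl)-2-[(1Z,3S,4S)-4-hydroxy-3-(methoxymethoxy)non-1-en-1-yl]-4-(methoxymethoxy)phenoxy}-2-methylbenzoate | CCCCC[C@H](O)[C@@H](OCOC)/C=C\c1c(Oc2ccc(C)c(c2)C(=O)OC)ccc(OCOC)c1C1OCCO1
F5 | step 17 | 5-{3-(1,3-dioxolan-2-yl)-2-[(1Z,3S,4S)-4-hydroxy-3-(methoxymethoxy)non-1-en-1-yl]-4-(methoxymethoxy)phenoxy}-2-methylbenzoic acid | CCCCC[C@H](O)[C@@H](OCOC)/C=C\c1c(Oc2ccc(C)c(c2)C(=O)O)ccc(OCOC)c1C1OCCO1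
F6 | step 16 | (3S,4S)-1-[2-(tert-butyldimethylsilyloxy)-6-(1,3-dioxolan-2-yl)-5-(methoxymethoxy)phenyl]-3-(methoxymethoxy)non-1-yn-4-ol | CCCCC[C@H](O)[C@@H](OCOC)C#Cc1c(O[Si](C)(C)C(C)(C)C)ccc(OCOC)c1C1OCCO1
F7 | step 16 | (1Z,3S,4S)-1-[2-(tert-butyldimethylsilyloxy)-6-(1,3-dioxolan-2-yl)-5-(methoxymethoxy)phenyl]-3-(methoxymethoxy)non-1-en-4-ol | CCCCC[C@H](O)[C@@H](OCOC)/C=C\c1c(O[Si](C)(C)C(C)(C)C)ccc(OCOC)c1C1OCCO1
F8 | step 16 | 5-iodo-2-methylbenzoate of F7 | CCCCC[C@H](OC(=O)c1cc(I)ccc1C)[C@@H](OCOC)/C=C\c1c(O[Si](C)(C)C(C)(C)C)ccc(OCOC)c1C1OCCO1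
F9 | step 16 | (1Z,3S,4S)-1-[6-(1,3-dioxolan-2-yl)-2-hydroxy-5-(methoxymethoxy)phenyl]-3-(methoxymethoxy)non-1-en-4-yl 5-iodo-2-methylbenzoate | CCCCC[C@H](OC(=O)c1cc(I)ccc1C)[C@@H](OCOC)/C=C\c1c(O)ccc(OCOC)c1C1OCCO1
F10 | step 13 | 1-methyl 3-[(1Z,3S,4S)-3-(methoxymethoxy)-1-(4,4,5,5-tetramethyl-1,3,2-dioxaborolan-2-yl)non-1-en-4-yl] 4-methylisophthalate | CCCCC[C@H](OC(=O)c1cc(ccc1C)C(=O)OC)[C@@H](OCOC)/C=C\B1OC(C)(C)C(C)(C)O1
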